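The constants used here stand for no real mixture; the rest is arithmetic.

Slowness is not my worry in beta: with the other concentrations as charged, the electrophile's half-life by the coupling alone is 0.11 min, short against the 4.0 min run, so the next charge hangs on how far the nucleophile reaches.

    electrophile + nucleophile → acid set free + target (k1 = 14.3 /M/s)
    nucleophile + acid set free ⇌ protonated nucleophile, settled at all times (K2 = 1.61 × 10⁵ /M)
    nucleophile + protic impurity → quenched reagent (k3 = 1290 /M/s)
    2 nucleophile → self-condensation product (k4 = 5.31 /M/s)

common to all: electrophile 5.0 mM; protic impurity 0.100 mM; time 4.0 min
- beta: nucleophile 1.50 equiv
- gamma: nucleophile 3.00 equiv

- part of the electrophile that has reacted at the end, beta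
- part of the electrophile that has reacted at the end, gamma
- what raising the equivalents of nucleophile from its lowest to its highest value here does to the part of the electrophile that has reacted (changes below 5 percentage points count as none) (no change / it rises / it falls)

I reckon with the fraction left. Let a be c(electrophile) over its charge, and b be c(nucleophile) over the same charge. Acid set free meets nucleophile with a balance term of 1200 at the start of beta, so early on each coupling costs 2 nucleophile, and I carry that cost through to the end of my reckoning as an approximation. The self-condensation stays in the reckoning, since just after the start of beta the coupling uses nucleophile at 0.90 of the rate at which self-condensation uses it. Dividing the two rates removes time: db/da = 2(1 + ρb/a), with the selectivity factor ρ = 0.371.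

I take the impurity off the charge first, because at any c(nucleophile) its fraction falls faster than the electrophile's by the factor 90.2. That leaves u usable equivalents, 1.48 in beta and 2.98 in gamma. Setting b to zero and writing w = 1 − 2ρ = 0.257 gives the stall fraction, the part of the electrophile left when free nucleophile is reckoned spent: a = (1 − uw/2)^(1/w). This is 44.0% for beta and 15.3% for gamma.

Protonated nucleophile can still hand back a trickle, so I commit to floors: 56.0% reacted in beta and 84.7% in gamma. The gap of 29 percentage points exceeds the margin of 5 points, so my trend is it rises, and I charge gamma.

The forecast gives 62% (58% to 66%) for beta, 88% (84% to 91%) for gamma and it rises, holding that “free nucleophile runs out within about a minute or two”. The simulation gives 61.3% for beta and 87.2% for gamma, and it rises by 26 points.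

Beta ends with 38.7% of its electrophile left, less than its stall fraction of 44.0%, and gamma with 12.8%, less than its 15.3%. The neighbouring flask is beta with 0.380 equiv of nucleophile. Its usable charge is 0.360 equivalents, so the stall fraction is 83.2%. At 4.00 min that flask holds 78.9% of its electrophile, with free nucleophile at 0.46% of its charge and target at 21.1%.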